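**Retrosynthetic overview** (atoms carry their isochromene numbers in the target; PMB = 4-methoxybenzyl)
1. The pyran ring is closed last by 6-endo-dig O-2–C-3 hydroalkoxylation of a hydroxy ynenone; the side chain is joined just before by Sonogashira coupling of ethynyl chloro-enone 13 with dienyl iodide 17.
2. The carbocycle (C-4a, C-5, C-6, C-7, C-8, C-8a) comes from a cyclopentenyl silyl ether by one-carbon ring expansion with dichlorocarbene; the inserted carbon is C-5 with its chlorine.
3. Enabling feature: the 2-chloro-enone C-4a=C-5(Cl)–C-6(=O) in the carbocycle is the fingerprint of a dihalocarbene/enol-ether expansion, and quaternary C-7 between C-6 and C-8 blocks enolisation and aromatisation; C-6, C-7, C-8, C-8a and C-4a therefore come from 2-methylcyclopentane-1,3-dione.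
4. Enol silane 11 comes from ethynylation at C-4a, after copper-catalysed asymmetric conjugate addition of PMBOCH2 to the achiral ene-dione 3 (sets C-8a and C-7), after acetoxylation and dehydrogenation of 1.
5. Ring order: five-membered carbocycle (bought), six-membered carbocycle (step 7), pyran (step 12).

Key step: step 7

Assumption: (R)-2-methylbutan-1-ol is taken as available enantiopure, and C-8a–H of the target (α to the C-8 ketone and vinylogously α to C-6) is treated as base-labile, so every operation after the ring expansion is kept neutral or weakly acidic.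

Step 1
Reactants: 1 2-methylcyclopentane-1,3-dione
Product: 2 2-methyl-1,3-dioxocyclopentan-2-yl acetate
Conditions: Pb(OAc)4, AcOH, rt
Reagents that add atoms: lead tetraacetate, CC(=O)O[Pb](OC(C)=O)(OC(C)=O)OC(C)=O
Why: α-Acetoxylation of the enolised 2-alkyl-1,3-dione by lead tetraacetate should give the fully substituted, non-enolisable carbon that becomes C-7 (no stereocentre yet, the molecule is achiral).

Step 2
Reactants: 2 2-methyl-1,3-dioxocyclopentan-2-yl acetate
Product: 3 2-methyl-1,3-dioxocyclopent-4-en-2-yl acetate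
Conditions: IBX (2-iodoxybenzoic acid), DMSO/fluorobenzene, 70 °C
Reagents that add atoms: none
Why: IBX dehydrogenation of the ketone through its enol should give the achiral ene-dione, whose two alkene carbons are enantiotopic.

Step 3
Reactants: 4 (tributylstannyl)methanol
Product: 5 tributyl{[(4-methoxybenzyl)oxy]methyl}stannane
Conditions: NaH, 4-methoxybenzyl chloride, Bu4NI (cat.), THF/DMF, 0 °C to rt
Reagents that add atoms: 4-methoxybenzyl chloride, COc1ccc(CCl)cc1
Why: Williamson etherification of the sodium alkoxide should give the protected hydroxymethyl-anion precursor.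

Step 4
Reactants: 3 2-methyl-1,3-dioxocyclopent-4-en-2-yl acetate; 5 tributyl{[(4-methoxybenzyl)oxy]methyl}stannane
Product: 9 (1S,4R)-4-{[(4-methoxybenzyl)oxy]methyl}-1-methyl-5-oxo-2-[(trimethylsilyl)oxy]cyclopent-2-en-1-yl acetate, via lithium reagent 6 (not isolated), via diorganozinc 7 (not isolated), via zinc enolate 8 (not isolated)
Conditions: 5, n-BuLi, THF, −78 °C; ZnBr2 (0.5 equiv per Li); then 3, Cu(OTf)2 (5 mol %), BINOL bis(1-phenylethyl)amine phosphoramidite (10 mol %, Feringa's matched diastereomer), toluene, −40 °C; then Me3SiOTf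
Reagents that add atoms: trimethylsilyl triflate, C[Si](C)(C)OS(=O)(=O)C(F)(F)F
Why: Tin–lithium exchange and transmetalation give the diorganozinc, which should add in a copper-catalysed asymmetric conjugate addition that desymmetrises the cyclopent-4-ene-1,3-dione: the chiral phosphoramidite (the antipode that leads to the 1S,4R series is used) picks one enantiotopic alkene carbon, the nucleophile enters anti to the acetoxy group (its acyl group lies over that ring face and the C–O dipole disfavours syn attack), so C-8a and with it C-7 are fixed, and Me3SiOTf traps the zinc enolate regiospecifically.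

Step 5
Reactants: 9 (1S,4R)-4-{[(4-methoxybenzyl)oxy]methyl}-1-methyl-5-oxo-2-[(trimethylsilyl)oxy]cyclopent-2-en-1-yl acetate
Product: 10 (1S,3R,4R)-3-ethynyl-4-{[(4-methoxybenzyl)oxy]methyl}-1-methyl-2,5-dioxocyclopentyl acetate
Conditions: 1-[(trimethylsilyl)ethynyl]-1,2-benziodoxol-3(1H)-one, Bu4NF, THF, −78 °C; AcOH quench at −78 °C
Reagents that add atoms: 1-[(trimethylsilyl)ethynyl]-1,2-benziodoxol-3(1H)-one, C[Si](C)(C)C#CI1OC(=O)c2ccccc12
Why: Fluoride releases the enolate and the ethynylbenziodoxolone, and electrophilic alkynylation of the enolate (addition to the iodonium alkyne, loss of 2-iodobenzoate, 1,2-shift in the alkylidene carbene) should form the C-4a–C-4 bond trans to the neighbouring CH2OPMB group; this new centre is erased in step 6.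

Step 6
Reactants: 10 (1S,3R,4R)-3-ethynyl-4-{[(4-methoxybenzyl)oxy]methyl}-1-methyl-2,5-dioxocyclopentyl acetate
Product: 11 (1S,4R)-3-ethynyl-4-{[(4-methoxybenzyl)oxy]methyl}-1-methyl-5-oxo-2-[(triethylsilyl)oxy]cyclopent-2-en-1-yl acetate
Conditions: Et3SiOTf, Et3N, CH2Cl2, −78 °C
Reagents that add atoms: triethylsilyl triflate, CC[Si](CC)(CC)OS(=O)(=O)C(F)(F)F
Why: Soft enolisation (silyl triflate/amine) should remove the more acidic propargylic α-hydrogen at C-4a rather than the hindered one at C-8a, giving the conjugated enyne enol silane without touching C-8a.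

Step 7
Reactants: 11 (1S,4R)-3-ethynyl-4-{[(4-methoxybenzyl)oxy]methyl}-1-methyl-5-oxo-2-[(triethylsilyl)oxy]cyclopent-2-en-1-yl acetate
Product: 13 (1R,5R)-3-chloro-4-ethynyl-5-{[(4-methoxybenzyl)oxy]methyl}-1-methyl-2,6-dioxocyclohex-3-en-1-yl acetate, via dichlorocyclopropane 12 (not isolated)
Conditions: PhHgCCl3, benzene, 80 °C
Reagents that add atoms: phenyl(trichloromethyl)mercury, ClC(Cl)(Cl)[Hg]c1ccccc1
Why: Thermal α-elimination of PhHgCl releases dichlorocarbene, which should add to the only electron-rich alkene, the C-6=C-4a silyl enol ether, closing a three-membered ring by [2+1] cheletropic addition to give the 6,6-dichloro-1-siloxybicyclo[3.1.0]hexane 12. Pushed by the siloxy group, 12 opens by disrotatory two-electron electrocyclic cleavage of the ring-fusion bond C-6–C-4a with loss of the endo chloride, so the five-membered ring becomes the six-membered one by insertion of the CCl carbon (C-5) between C-6 and C-4a, and chloride then takes the silyl group from the oxocarbenium ion. The closest known reaction is the dihalocarbene ring expansion of cyclopentanone silyl enol ethers to 2-chlorocyclohex-2-enones. No stereocentre of the product is made here (the two ring-fusion centres of 12 vanish on opening, so the face of carbene attack does not matter), and C-7 and C-8a survive because the medium is neutral and C-7 is quaternary. The step needs chemoselectivity for the enol ether over the alkyne, the anisyl ring and the ketone, which the electrophilic carbene provides, and a single site of insertion, which the position of the enol silane from step 6 fixes; C-4a carries carbon and not a halogen, so only a chloride of the CCl2 carbon can leave. The same operation installs the vinyl chloride and the C-4a=C-5 enone and turns the electron-rich enyne into an ynenone polarised for O-attack at C-3.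

Step 8
Reactants: 14 (R)-2-methylbutan-1-ol
Product: 16 (2E,4R)-2,4-dimethylhex-2-enal, via aldehyde 15 (not isolated)
Conditions: TEMPO (cat.), PhI(OAc)2, CH2Cl2, rt; then Ph3P=C(CH3)CHO, 40 °C
Reagents that add atoms: 2-(triphenylphosphoranylidene)propanal, CC(C=O)=P(c1ccccc1)(c1ccccc1)c1ccccc1
Why: Base-free oxoammonium oxidation should give the configurationally labile aldehyde, which the stabilised ylide converts in the same flask into the (E)-enal by a Wittig reaction.

Step 9
Reactants: 16 (2E,4R)-2,4-dimethylhex-2-enal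
Product: 17 (1E,3E,5R)-1-iodo-3,5-dimethylhepta-1,3-diene
Conditions: CrCl2, CHI3, THF/1,4-dioxane, 0 °C to rt
Reagents that add atoms: iodoform, IC(I)I
Why: Takai olefination (geminal dichromium reagent from CHI3 and CrCl2) should convert the aldehyde into the (E)-vinyl iodide.

Step 10
Reactants: 13 (1R,5R)-3-chloro-4-ethynyl-5-{[(4-methoxybenzyl)oxy]methyl}-1-methyl-2,6-dioxocyclohex-3-en-1-yl acetate; 17 (1E,3E,5R)-1-iodo-3,5-dimethylhepta-1,3-diene
Product: 18 (1R,5R)-3-chloro-4-[(3E,5E,7R)-5,7-dimethylnona-3,5-dien-1-yn-1-yl]-5-{[(4-methoxybenzyl)oxy]methyl}-1-methyl-2,6-dioxocyclohex-3-en-1-yl acetate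
Conditions: PdCl2(PPh3)2 (5 mol %), CuI (10 mol %), iPr2NEt, THF, 0 °C
Reagents that add atoms: none
Why: Sonogashira coupling of the terminal alkyne with the dienyl iodide should proceed with retention of alkene geometry and leave the vinyl chloride alone; a hindered amine at low temperature is used because C-8a–H is acidic.

Step 11
Reactants: 18 (1R,5R)-3-chloro-4-[(3E,5E,7R)-5,7-dimethylnona-3,5-dien-1-yn-1-yl]-5-{[(4-methoxybenzyl)oxy]methyl}-1-methyl-2,6-dioxocyclohex-3-en-1-yl acetate
Product: 19 (1R,5R)-3-chloro-4-[(3E,5E,7R)-5,7-dimethylnona-3,5-dien-1-yn-1-yl]-5-(hydroxymethyl)-1-methyl-2,6-dioxocyclohex-3-en-1-yl acetate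
Conditions: DDQ, CH2Cl2/pH 7 phosphate buffer, 0 °C
Reagents that add atoms: none
Why: Oxidative cleavage of the 4-methoxybenzyl ether by DDQ (hydride abstraction, hydrolysis of the oxocarbenium ion) should free the primary alcohol under buffered, non-basic conditions.

Step 12
Reactants: 19 (1R,5R)-3-chloro-4-[(3E,5E,7R)-5,7-dimethylnona-3,5-dien-1-yn-1-yl]-5-(hydroxymethyl)-1-methyl-2,6-dioxocyclohex-3-en-1-yl acetate
Product: 20 (7R,8aR)-5-chloro-3-[(1E,3E,5R)-3,5-dimethylhepta-1,3-dien-1-yl]-7-methyl-6,8-dioxo-6,7,8,8a-tetrahydro-1H-isochromen-7-yl acetate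
Conditions: Ph3PAuNTf2 (5 mol %), CH2Cl2, 0 °C to rt
Reagents that add atoms: none
Why: Gold-catalysed 6-endo-dig hydroalkoxylation should close the pyran: the alkyne carbon distal to the chloro-enone (C-3) is the Michael-type terminus and carries the cation-stabilising diene, so oxygen attacks there and protodeauration gives the enol ether, with no base and no change at C-7 or C-8a.

**Compound list**
1 | 2-methylcyclopentane-1,3-dione | CC1C(=O)CCC1=O | starting material
2 | 2-methyl-1,3-dioxocyclopentan-2-yl acetate | CC(=O)OC1(C)C(=O)CCC1=O | intermediate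
3 | 2-methyl-1,3-dioxocyclopent-4-en-2-yl acetate | CC(=O)OC1(C)C(=O)C=CC1=O | intermediate
4 | (tributylstannyl)methanol | OC[Sn](CCCC)(CCCC)CCCC | starting material
5 | tributyl{[(4-methoxybenzyl)oxy]methyl}stannane | CCCC[Sn](CCCC)(CCCC)COCc1ccc(OC)cc1 | intermediate
6 | {[(4-methoxybenzyl)oxy]methyl}lithium | [Li]COCc1ccc(OC)cc1 | intermediate
7 | bis{[(4-methoxybenzyl)oxy]methyl}zinc | COc1ccc(COC[Zn]COCc2ccc(OC)cc2)cc1 | intermediate
8 | zinc enolate corresponding to 9 (O–ZnCH2OPMB in place of O–SiMe3) | C1=C(O[Zn]COCc2ccc(OC)cc2)[C@](C)(OC(C)=O)C(=O)[C@H]1COCc3ccc(OC)cc3 | intermediate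
9 | (1S,4R)-4-{[(4-methoxybenzyl)oxy]methyl}-1-methyl-5-oxo-2-[(trimethylsilyl)oxy]cyclopent-2-en-1-yl acetate | C1=C(O[Si](C)(C)C)[C@](C)(OC(C)=O)C(=O)[C@H]1COCc2ccc(OC)cc2 | intermediate
10 | (1S,3R,4R)-3-ethynyl-4-{[(4-methoxybenzyl)oxy]methyl}-1-methyl-2,5-dioxocyclopentyl acetate | C#C[C@@H]1C(=O)[C@](C)(OC(C)=O)C(=O)[C@H]1COCc2ccc(OC)cc2 | intermediate
11 | (1S,4R)-3-ethynyl-4-{[(4-methoxybenzyl)oxy]methyl}-1-methyl-5-oxo-2-[(triethylsilyl)oxy]cyclopent-2-en-1-yl acetate | C#CC1=C(O[Si](CC)(CC)CC)[C@](C)(OC(C)=O)C(=O)[C@H]1COCc2ccc(OC)cc2 | intermediate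
12 | (1R,2S,4R,5R)-6,6-dichloro-5-ethynyl-4-{[(4-methoxybenzyl)oxy]methyl}-2-methyl-3-oxo-1-[(triethylsilyl)oxy]bicyclo[3.1.0]hexan-2-yl acetate (drawn for carbene attack anti to CH2OPMB; the other face gives the same product) | C#C[C@@]12C(Cl)(Cl)[C@]1(O[Si](CC)(CC)CC)[C@](C)(OC(C)=O)C(=O)[C@H]2COCc3ccc(OC)cc3 | intermediate
13 | (1R,5R)-3-chloro-4-ethynyl-5-{[(4-methoxybenzyl)oxy]methyl}-1-methyl-2,6-dioxocyclohex-3-en-1-yl acetate | C#CC1=C(Cl)C(=O)[C@](C)(OC(C)=O)C(=O)[C@H]1COCc2ccc(OC)cc2 | intermediate
14 | (R)-2-methylbutan-1-ol | CC[C@@H](C)CO | starting material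
15 | (R)-2-methylbutanal | CC[C@@H](C)C=O | intermediate
16 | (2E,4R)-2,4-dimethylhex-2-enal | CC[C@@H](C)/C=C(C)/C=O | intermediate
17 | (1E,3E,5R)-1-iodo-3,5-dimethylhepta-1,3-diene | CC[C@@H](C)/C=C(C)/C=C/I | intermediate
18 | (1R,5R)-3-chloro-4-[(3E,5E,7R)-5,7-dimethylnona-3,5-dien-1-yn-1-yl]-5-{[(4-methoxybenzyl)oxy]methyl}-1-methyl-2,6-dioxocyclohex-3-en-1-yl acetate | CC[C@@H](C)/C=C(C)/C=C/C#CC1=C(Cl)C(=O)[C@](C)(OC(C)=O)C(=O)[C@H]1COCc2ccc(OC)cc2 | intermediate
19 | (1R,5R)-3-chloro-4-[(3E,5E,7R)-5,7-dimethylnona-3,5-dien-1-yn-1-yl]-5-(hydroxymethyl)-1-methyl-2,6-dioxocyclohex-3-en-1-yl acetate | CC[C@@H](C)/C=C(C)/C=C/C#CC1=C(Cl)C(=O)[C@](C)(OC(C)=O)C(=O)[C@H]1CO | intermediate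
20 | (7R,8aR)-5-chloro-3-[(1E,3E,5R)-3,5-dimethylhepta-1,3-dien-1-yl]-7-methyl-6,8-dioxo-6,7,8,8a-tetrahydro-1H-isochromen-7-yl acetate | CC[C@@H](C)/C=C(C)/C=C/C1=CC2=C(Cl)C(=O)[C@](C)(OC(C)=O)C(=O)[C@H]2CO1 | target

Total step count: 12. Longest linear sequence: 9 steps (steps 1, 2, 4, 5, 6, 7, 10, 11, 12).

**Steps most likely to fail**

Step 4. The α-alkoxymethyl group may transfer sluggishly from zinc, or the discrimination between the two enantiotopic alkene carbons and between the acetoxy and methyl faces may be too weak, which would erode both the C-8a and the C-7 configuration. The fallback sets out from 3 and separates the two events. A copper-hydride asymmetric 1,4-hydrosilylation (Cu(OAc)2, (R)-DTBM-SEGPHOS or its antipode, PhMe2SiH, toluene) should desymmetrise 3 without forming a carbon–carbon bond and give the enol silane (R)-2-{[dimethyl(phenyl)silyl]oxy}-1-methyl-5-oxocyclopent-2-en-1-yl acetate F1. A Mukaiyama-type alkylation of F1 with 4-methoxybenzyl chloromethyl ether and catalytic ZnBr2 (CH2Cl2, −40 °C), anti to the acetoxy group, should then give the diketone (1S,3R)-3-{[(4-methoxybenzyl)oxy]methyl}-1-methyl-2,5-dioxocyclopentyl acetate F2. Kinetic deprotonation at the unhindered methylene (LiHMDS, Me3SiCl, THF, −78 °C) returns to the route at 9.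

Step 5. The enolate may be alkynylated twice, or the α-ethynyl ketone may isomerise to the allenyl ketone in the fluoride medium. The fallback sets out from 9 and builds the enyne by cross-coupling instead of electrophilic alkynylation. Iodination of the enol silane with N-iodosuccinimide (THF, −78 °C) should give the iodo ketone (1R,3S,4R)-3-iodo-4-{[(4-methoxybenzyl)oxy]methyl}-1-methyl-2,5-dioxocyclopentyl acetate F3. Deprotonation at the iodine-bearing carbon and O-silylation (LiHMDS, Et3SiCl, THF, −78 °C) should give the iodo enol silane (1S,4R)-3-iodo-4-{[(4-methoxybenzyl)oxy]methyl}-1-methyl-5-oxo-2-[(triethylsilyl)oxy]cyclopent-2-en-1-yl acetate F4. Negishi coupling of F4 with ethynylzinc bromide (from ethynylmagnesium bromide and ZnBr2; Pd(PPh3)4, THF, rt) comes back to the route at 11.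

Step 10. The amine may epimerise C-8a, eliminate the PMBO group through the C-8a enolate, or add to the ynenone. The fallback sets out from 13 and replaces the base-mediated coupling by a neutral Stille coupling. Stannylation of the terminal alkyne with Bu3SnOMe (THF, rt, methanol removed) should give the alkynylstannane (1R,5R)-3-chloro-5-{[(4-methoxybenzyl)oxy]methyl}-1-methyl-2,6-dioxo-4-[(tributylstannyl)ethynyl]cyclohex-3-en-1-yl acetate F5. Coupling of F5 with 17 (Pd2(dba)3, AsPh3, THF, rt) returns to the route at 18.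

**Further compounds**
F1 | step 4 | (R)-2-{[dimethyl(phenyl)silyl]oxy}-1-methyl-5-oxocyclopent-2-en-1-yl acetate | C1=C(O[Si](C)(C)c2ccccc2)[C@@](C)(OC(C)=O)C(=O)C1
F2 | step 4 | (1S,3R)-3-{[(4-methoxybenzyl)oxy]methyl}-1-methyl-2,5-dioxocyclopentyl acetate | C1C(=O)[C@](C)(OC(C)=O)C(=O)[C@H]1COCc2ccc(OC)cc2
F3 | step 5 | (1R,3S,4R)-3-iodo-4-{[(4-methoxybenzyl)oxy]methyl}-1-methyl-2,5-dioxocyclopentyl acetate | I[C@@H]1C(=O)[C@](C)(OC(C)=O)C(=O)[C@H]1COCc2ccc(OC)cc2
F4 | step 5 | (1S,4R)-3-iodo-4-{[(4-methoxybenzyl)oxy]methyl}-1-methyl-5-oxo-2-[(triethylsilyl)oxy]cyclopent-2-en-1-yl acetate | IC1=C(O[Si](CC)(CC)CC)[C@](C)(OC(C)=O)C(=O)[C@H]1COCc2ccc(OC)cc2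
F5 | step 10 | (1R,5R)-3-chloro-5-{[(4-methoxybenzyl)oxy]methyl}-1-methyl-2,6-dioxo-4-[(tributylstannyl)ethynyl]cyclohex-3-en-1-yl acetate | CCCC[Sn](CCCC)(CCCC)C#CC1=C(Cl)C(=O)[C@](C)(OC(C)=O)C(=O)[C@H]1COCc2ccc(OC)cc2
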